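It was impossible to read a reagent effect from the elm and oak runs, for both held 0.375 M of reagent and 0.075 M of substrate and differed in free catalyst, 5.7 mM against 7.6 mM.

| flask | substrate | reagent | free catalyst | remark | time |
|---|---|---|---|---|---|
| elm | 0.075 M | 0.375 M | 5.7 mM | run made earlier |  |
| oak | 0.075 M | 0.375 M | 7.6 mM | run made earlier |  |
| Wednesday's | 0.075 M | 0.375 M | 3.8 mM |  | 50 min |
| Friday's | 0.050 M | 0.100 M | 3.8 mM |  | 50 min |

| run | time / min | target / % | side product / % |
|---|---|---|---|
| elm | 1.33 | 19.2 | 1.1 |
| elm | 4.00 | 55.2 | 5.7 |
| elm | 6.00 | 72.6 | 7.9 |
| elm | 10.0 | 88.5 | 10.4 |
| oak | 0.833 | 15.5 | 0 |
| oak | 2.00 | 39.7 | 4.6 |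
| oak | 4.00 | 68.3 | 5.9 |
| oak | 10.0 | 92.1 | 9.7 |

(each reading ± 1 percentage point)

- a species is counted by the substrate in it: one side product counts as two
- reactions considered so far: substrate + free catalyst <-> catalyst intermediate A; reagent + catalyst intermediate A -> catalyst intermediate B; catalyst intermediate B -> free catalyst + target; substrate + target -> side product

* the flask that ends with the higher share of target in all that became target or side product, or "neither" when 2 percentage points or less lies between them (Wednesday's / Friday's / neither)
* share of target in all that became target or side product, Wednesday's
* share of target in all that became target or side product, Friday's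

Side product forms when substrate meets target, so I expected the side fraction, the part of the converted substrate that ended as side product, to grow with the substrate charge and shrink with the catalyst charge as long as reagent stayed at elm's charge, 5.00 equivalents, where I treated its step as pseudo-first-order. I read 0.00799 from elm's last reading as the side load, the side fraction times the catalyst charge over the substrate charge; oak's last reading gave 0.00966, a gap to hold beside a scatter of 1 percentage point on 9.7% of side product. Wednesday's flask kept elm's reagent, so the load gave it a side fraction of 15.8% and a share of target of 84.2%.

Friday's flask stood past the border of this rule, at 2.00 equivalents, with reagent lower than elm's by a factor of 3.75. For Friday's the load gave 10.5% if reagent did not matter and, multiplied by that factor, 39.4% if reagent paced the turnover entirely. I took the middle, a share near 75.0%, and so named Wednesday's flask.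

The forecast differed from my reckoning: it stood at 85% for Wednesday's and 86% for Friday's, hence neither, with the words “the lower reagent may hurt, and no run varied reagent”.

The simulation gave 84.0% for Wednesday's and 72.1% for Friday's, so Wednesday's flask ended higher.

    substrate + free catalyst ⇌ catalyst intermediate A (K = 43.0 /M, k = 22.0 /M/s)
    reagent + catalyst intermediate A → catalyst intermediate B (k = 0.190 /M/s)
    catalyst intermediate B → free catalyst + target (k = 0.140 /s)
    substrate + target → side product (k = 0.0110 /M/s)

Friday's flask ended at 72.1% mainly because of its lower reagent: charged with Wednesday's reagent, it gave 90.8%, a side fraction of 9.20% beside the 10.5% from the side load. On a neighbour of Wednesday's charged with 0.30 M of substrate, the load gave a side fraction of 63.1%; the computed flask ended with 66.2% side product and a share of target of 33.8%.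

(The earlier runs and the new flask come from a simulation for substances that don't exist; noise was put on by code.)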